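**Strategy.** The route rests on the bond between C8 of the chromanone carbocycle (ring A) and the benzylic carbon of the 3-phenylpropanoate chain. It is made by an isothiourea-catalysed Michael addition–lactonisation. The aromatic chromanone, already carrying the pinene-derived cyclobutylmethyl group at C6, attacks a cinnamoyl ammonium ion through C8 and closes a temporary lactone through the neighbouring 7-OH. One operation thus joins both fragments, sets the benzylic stereocentre and ties up O7. The step exploits the enol unit C8–C7–O7 of the phloroglucinol ring, its only unsubstituted C–H next to a free OH. The lactone is opened in the last step, where palladium-catalysed prenylation dearomatises C6.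

Key step: step 12

Atom numbering: chromanone numbering (O1, C2, C3, C4, C4a, C5, C6, C7, C8, C8a) is used for the bicyclic core in all compounds.

Assumption: the catalyst enantiomers named in steps 12 and 13 follow the usual transition-state models for these catalyst classes (the antipodes are equally accessible should the opposite sense be required), and the tertiary prenyl carbonate of step 13 is taken as a purchasable reagent.

Step 1
Reactants: 1 (1S,5S)-(−)-verbenone
Product: 2 (1S,3R)-3-acetyl-2,2-dimethylcyclobutane-1-carboxylic acid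
Conditions: RuCl3·xH2O (2 mol%), NaIO4 (4.2 equiv), MeCN/EtOAc/H2O, rt
Reagents that add atoms: sodium periodate [Na+].[O-]I(=O)(=O)=O; water O
Why: RuO4 generated in situ cleaves the enone C=C bond (oxidative alkene cleavage) and the resulting α-keto acid loses the former C3 as CO2, leaving both bridgehead stereocentres, and hence the cis-1,3 relationship, of the chiral-pool terpene untouched.

Step 2
Reactants: 2 (1S,3R)-3-acetyl-2,2-dimethylcyclobutane-1-carboxylic acid
Product: 3 (1S,3S)-2,2-dimethyl-3-(prop-1-en-2-yl)cyclobutane-1-carboxylic acid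
Conditions: Ph3PCH3Br (2.5 equiv), KOtBu (2.4 equiv), THF, 0 °C to rt; HCl work-up
Reagents that add atoms: methyltriphenylphosphonium bromide C[P+](c1ccccc1)(c1ccccc1)c1ccccc1.[Br-]
Why: Wittig methylenation of the methyl ketone (the carboxylate is inert to the ylide), run cold so that ylide addition outruns enolisation and the cis ring stereochemistry, which is also the preferred 1,3-arrangement, is kept.

Step 3
Reactants: 3 (1S,3S)-2,2-dimethyl-3-(prop-1-en-2-yl)cyclobutane-1-carboxylic acid
Product: 4 [(1S,3S)-2,2-dimethyl-3-(prop-1-en-2-yl)cyclobutyl]methanol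
Conditions: LiAlH4, THF, 0 °C to rt
Reagents that add atoms: none
Why: Hydride reduction of the carboxylic acid to the primary alcohol; the unactivated alkene and the stereocentres are not affected.

Step 4
Reactants: 4 [(1S,3S)-2,2-dimethyl-3-(prop-1-en-2-yl)cyclobutyl]methanol
Product: 5 (1S,3S)-1-(iodomethyl)-2,2-dimethyl-3-(prop-1-en-2-yl)cyclobutane
Conditions: PPh3, I2, imidazole, CH2Cl2, 0 °C to rt
Reagents that add atoms: iodine II
Why: Appel-type iodination by SN2 displacement at the primary carbon, so no stereocentre is involved.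

Step 5
Reactants: 6 ethyl (S)-3-hydroxybutanoate
Product: 7 ethyl (2S,3S)-3-hydroxy-2-methylbutanoate
Conditions: LDA (2.2 equiv), THF, −50 °C; MeI, DMPU, −50 to 0 °C
Reagents that add atoms: iodomethane CI
Why: Fráter–Seebach alkylation, in which the chelated dianion is methylated anti to the C3 substituent to give the (2S,3S) isomer; only C3 matters later because C2 becomes the epimerisable C3 of the chromanone.

Step 6
Reactants: 7 ethyl (2S,3S)-3-hydroxy-2-methylbutanoate; 8 phloroglucinol (3 equiv)
Product: 9 ethyl (2S,3R)-3-(3,5-dihydroxyphenoxy)-2-methylbutanoate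
Conditions: PPh3, DIAD, THF, 0 °C to rt
Reagents that add atoms: none
Why: Mitsunobu etherification of the acidic triol (in excess for mono-substitution) proceeds by SN2 with inversion, turning the 3S carbinol into the 3R aryl ether that becomes C2 of the chromanone.

Step 7
Reactants: 9 ethyl (2S,3R)-3-(3,5-dihydroxyphenoxy)-2-methylbutanoate
Product: 10 (2R,3R)-5,7-dihydroxy-2,3-dimethylchroman-4-one
Conditions: Eaton's reagent (P2O5 in MeSO3H), 60 °C
Reagents that add atoms: none
Why: Acid-mediated intramolecular Friedel–Crafts acylation by the ester onto the strongly activated ring (both positions ortho to the ether oxygen are equivalent) closes the pyranone, and enolisation in the acid should equilibrate C3 to the more stable 2,3-trans isomer while the ether stereocentre C2 is not touched.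

Step 8
Reactants: 10 (2R,3R)-5,7-dihydroxy-2,3-dimethylchroman-4-one
Product: 11 (2R,3R)-5-hydroxy-7-(methoxymethoxy)-2,3-dimethylchroman-4-one
Conditions: MOMCl (1.1 equiv), i-Pr2NEt (1.2 equiv), CH2Cl2, 0 °C
Reagents that add atoms: chloromethyl methyl ether COCCl
Why: The non-chelated, more acidic 7-OH is alkylated selectively because the 5-OH is hydrogen-bonded to the C4 ketone, a standard regioselective protection of 5,7-dihydroxychromanones.

Step 9
Reactants: 11 (2R,3R)-5-hydroxy-7-(methoxymethoxy)-2,3-dimethylchroman-4-one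
Product: 12 (2R,3R)-5-hydroxy-6-iodo-7-(methoxymethoxy)-2,3-dimethylchroman-4-one
Conditions: BnMe3N·ICl2 (1.05 equiv), CaCO3, CH2Cl2/MeOH, rt
Reagents that add atoms: benzyltrimethylammonium dichloroiodate C[N+](C)(C)Cc1ccccc1.Cl[I-]Cl
Why: Electrophilic iodination by the dichloroiodate is directed ortho to the free chelated 5-OH (and para to the ring oxygen), i.e. to C6, leaving C8 unsubstituted, as known for 5-hydroxy-7-alkoxy chromones and flavones.

Step 10
Reactants: 5 (1S,3S)-1-(iodomethyl)-2,2-dimethyl-3-(prop-1-en-2-yl)cyclobutane (1.5 equiv); 12 (2R,3R)-5-hydroxy-6-iodo-7-(methoxymethoxy)-2,3-dimethylchroman-4-one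
Product: 15 (2R,3R)-6-{[(1R,3S)-2,2-dimethyl-3-(prop-1-en-2-yl)cyclobutyl]methyl}-5-hydroxy-7-(methoxymethoxy)-2,3-dimethylchroman-4-one, via cyclobutylmethyllithium 13 (not isolated), via cyclobutylmethylzinc chloride 14 (not isolated)
Conditions: 5, t-BuLi (2.1 equiv per 5), Et2O/pentane, −78 °C; ZnCl2 in THF, −78 °C to rt; then 12, Pd(OAc)2 (5 mol%), SPhos (10 mol%), THF, rt to 45 °C
Reagents that add atoms: none
Why: Negishi sp3–sp2 coupling, in which iodine–lithium exchange and transmetalation to zinc avoid radical intermediates that could open the cyclobutylcarbinyl unit, the alkylzinc tolerates the phenol proton, and no stereocentre is involved.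

Step 11
Reactants: 15 (2R,3R)-6-{[(1R,3S)-2,2-dimethyl-3-(prop-1-en-2-yl)cyclobutyl]methyl}-5-hydroxy-7-(methoxymethoxy)-2,3-dimethylchroman-4-one
Product: 16 (2R,3R)-6-{[(1R,3S)-2,2-dimethyl-3-(prop-1-en-2-yl)cyclobutyl]methyl}-5,7-dihydroxy-2,3-dimethylchroman-4-one
Conditions: ZnBr2 (1 equiv), n-PrSH (2 equiv), CH2Cl2, 0 °C to rt
Reagents that add atoms: none
Why: Lewis-acid-assisted thiolysis of the aryl methoxymethyl ether under conditions too mild to protonate the isopropenyl group or to enolise the chromanone.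

Step 12
Reactants: 16 (2R,3R)-6-{[(1R,3S)-2,2-dimethyl-3-(prop-1-en-2-yl)cyclobutyl]methyl}-5,7-dihydroxy-2,3-dimethylchroman-4-one; 17 (E,E)-cinnamic anhydride (1.3 equiv)
Product: 18 (2R,3R,10S)-6-{[(1R,3S)-2,2-dimethyl-3-(prop-1-en-2-yl)cyclobutyl]methyl}-5-hydroxy-2,3-dimethyl-10-phenyl-2,3,9,10-tetrahydro-4H,8H-pyrano[2,3-f]chromene-4,8-dione (the 4-phenyl-dihydrocoumarin lactone between O7 and C8)
Conditions: (2R,3S)-HyperBTM (10 mol%), i-Pr2NEt (1.3 equiv), CH2Cl2, rt; dilute HCl wash
Reagents that add atoms: none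
Why: The isothiourea is acylated by 17 to a cinnamoyl ammonium ion held planar and s-cis by an S···O contact; the 7-phenoxide of 16 adds through C8, its only unsubstituted ring carbon, to the β-carbon (Michael addition), and the acyl ammonium so formed is captured by O7 (6-exo-trig lactonisation) with release of the catalyst. This is the α,β-unsaturated acyl ammonium Michael addition–lactonisation known for cyclic 1,3-dicarbonyl enols and naphthols. The benzylic stereocentre (10S) is set by the catalyst: the pseudo-axial C2 phenyl group of the (2R,3S) catalyst shields one face of the enoyl unit, and the existing stereocentres of 16 are too remote to compete. Site selectivity is structural (C6 is alkylated and O1 is an ether, so only the C8/O7 pair can close a six-membered lactone), and O-cinnamoylation of the phenols is harmless because such aryl esters re-enter the cycle by acyl transfer to the catalyst.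

Step 13
Reactants: 18 the dihydrocoumarin lactone of step 12; 19 tert-butyl 2-methylbut-3-en-2-yl carbonate (1.2 equiv)
Product: 21 (3S)-3-[(2R,3R,6R)-6-{[(1R,3S)-2,2-dimethyl-3-(prop-1-en-2-yl)cyclobutyl]methyl}-5-hydroxy-2,3-dimethyl-6-(3-methylbut-2-en-1-yl)-4,7-dioxo-3,4,6,7-tetrahydro-2H-chromen-8-yl]-3-phenylpropanoic acid, via dipotassium carboxylate phenoxide 20 (not isolated)
Conditions: KOSiMe3 (2.1 equiv), THF, 0 °C; then 19, Pd2(dba)3·CHCl3 (2.5 mol%), (1R,2R)-N,N'-bis[2-(diphenylphosphanyl)benzoyl]cyclohexane-1,2-diamine (7.5 mol%), 0 °C to rt; aqueous HCl to pH 3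
Reagents that add atoms: potassium trimethylsilanolate C[Si](C)(C)[O-].[K+]
Why: The silanolate opens the aryl lactone to the carboxylate/7-phenoxide dianion without water, and Tsuji–Trost alkylation by the π-prenyl palladium complex then takes place at C6 (the ring carbon flanked by two oxygens and not screened by the bulky C8 side chain) through the unsubstituted allyl terminus, giving the linear prenyl group and a stable vinylogous acid with no aromatic sink, while the chiral diphosphine should select the face of the planar phenoxide and so set the 6R quaternary centre (carboxylate O-prenylation is reversible under zerovalent palladium).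

**Compound list**

1 | (1S,5S)-(−)-verbenone, (1S,5S)-4,6,6-trimethylbicyclo[3.1.1]hept-3-en-2-one | CC1=CC(=O)[C@H]2C[C@@H]1C2(C)C | starting material
2 | (1S,3R)-3-acetyl-2,2-dimethylcyclobutane-1-carboxylic acid (cis-pinononic acid) | CC(=O)[C@@H]1C[C@H](C(=O)O)C1(C)C | intermediate
3 | (1S,3S)-2,2-dimethyl-3-(prop-1-en-2-yl)cyclobutane-1-carboxylic acid | C=C(C)[C@@H]1C[C@H](C(=O)O)C1(C)C | intermediate
4 | [(1S,3S)-2,2-dimethyl-3-(prop-1-en-2-yl)cyclobutyl]methanol | C=C(C)[C@@H]1C[C@H](CO)C1(C)C | intermediate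
5 | (1S,3S)-1-(iodomethyl)-2,2-dimethyl-3-(prop-1-en-2-yl)cyclobutane | C=C(C)[C@@H]1C[C@H](CI)C1(C)C | intermediate
6 | ethyl (S)-3-hydroxybutanoate | C[C@H](O)CC(=O)OCC | starting material
7 | ethyl (2S,3S)-3-hydroxy-2-methylbutanoate | C[C@H](O)[C@H](C)C(=O)OCC | intermediate
8 | phloroglucinol (benzene-1,3,5-triol) | Oc1cc(O)cc(O)c1 | starting material
9 | ethyl (2S,3R)-3-(3,5-dihydroxyphenoxy)-2-methylbutanoate | Oc1cc(O)cc(c1)O[C@H](C)[C@H](C)C(=O)OCC | intermediate
10 | (2R,3R)-5,7-dihydroxy-2,3-dimethylchroman-4-one | Oc1cc(O)c2c(c1)O[C@H](C)[C@@H](C)C2=O | intermediate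
11 | (2R,3R)-5-hydroxy-7-(methoxymethoxy)-2,3-dimethylchroman-4-one | COCOc1cc(O)c2c(c1)O[C@H](C)[C@@H](C)C2=O | intermediate
12 | (2R,3R)-5-hydroxy-6-iodo-7-(methoxymethoxy)-2,3-dimethylchroman-4-one | COCOc1c(I)c(O)c2c(c1)O[C@H](C)[C@@H](C)C2=O | intermediate
13 | {[2,2-dimethyl-3-(prop-1-en-2-yl)cyclobutyl]methyl}lithium, configuration as in 5 | C=C(C)[C@@H]1C[C@H](C[Li])C1(C)C | intermediate
14 | {[2,2-dimethyl-3-(prop-1-en-2-yl)cyclobutyl]methyl}zinc chloride, configuration as in 5 | C=C(C)[C@@H]1C[C@H](C[Zn]Cl)C1(C)C | intermediate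
15 | (2R,3R)-6-{[(1R,3S)-2,2-dimethyl-3-(prop-1-en-2-yl)cyclobutyl]methyl}-5-hydroxy-7-(methoxymethoxy)-2,3-dimethylchroman-4-one | C=C(C)[C@@H]1C[C@H](Cc2c(OCOC)cc3O[C@H](C)[C@@H](C)C(=O)c3c2O)C1(C)C | intermediate
16 | (2R,3R)-6-{[(1R,3S)-2,2-dimethyl-3-(prop-1-en-2-yl)cyclobutyl]methyl}-5,7-dihydroxy-2,3-dimethylchroman-4-one | C=C(C)[C@@H]1C[C@H](Cc2c(O)cc3O[C@H](C)[C@@H](C)C(=O)c3c2O)C1(C)C | intermediate
17 | (E,E)-cinnamic anhydride | O=C(/C=C/c1ccccc1)OC(=O)/C=C/c1ccccc1 | starting material
18 | (2R,3R,10S)-6-{[(1R,3S)-2,2-dimethyl-3-(prop-1-en-2-yl)cyclobutyl]methyl}-5-hydroxy-2,3-dimethyl-10-phenyl-2,3,9,10-tetrahydro-4H,8H-pyrano[2,3-f]chromene-4,8-dione | C=C(C)[C@@H]1C[C@H](Cc2c3OC(=O)C[C@@H](c4ccccc4)c3c5O[C@H](C)[C@@H](C)C(=O)c5c2O)C1(C)C | intermediate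
19 | tert-butyl 2-methylbut-3-en-2-yl carbonate | C=CC(C)(C)OC(=O)OC(C)(C)C | starting material
20 | dipotassium salt (carboxylate and 7-phenoxide) of (3S)-3-[(2R,3R)-6-{[(1R,3S)-2,2-dimethyl-3-(prop-1-en-2-yl)cyclobutyl]methyl}-5,7-dihydroxy-2,3-dimethyl-4-oxochroman-8-yl]-3-phenylpropanoic acid | C=C(C)[C@@H]1C[C@H](Cc2c([O-])c([C@@H](CC(=O)[O-])c3ccccc3)c3O[C@H](C)[C@@H](C)C(=O)c3c2O)C1(C)C.[K+].[K+] | intermediate
21 | (3S)-3-[(2R,3R,6R)-6-{[(1R,3S)-2,2-dimethyl-3-(prop-1-en-2-yl)cyclobutyl]methyl}-5-hydroxy-2,3-dimethyl-6-(3-methylbut-2-en-1-yl)-4,7-dioxo-3,4,6,7-tetrahydro-2H-chromen-8-yl]-3-phenylpropanoic acid | C=C(C)[C@@H]1C[C@H](C[C@@]2(CC=C(C)C)C(=O)C([C@@H](CC(=O)O)c3ccccc3)=C3O[C@H](C)[C@@H](C)C(=O)C3=C2O)C1(C)C | target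

**Step count.** Total: 13 steps. Longest linear sequence: 9 steps (6 to 21 through steps 5 to 13); the cyclobutane branch (1 to 5) joins at step 10.

**Steps most likely to fail**

Step 13. The chiral palladium complex may not discriminate the two faces of the planar phenoxide, giving both C6 epimers, and O-prenylation of the carboxylate may stall turnover. The fallback sets out from 18 and returns at 21. Methanolysis of 18 (NaOMe, MeOH, 0 °C) would give methyl (3S)-3-[(2R,3R)-6-{[(1R,3S)-2,2-dimethyl-3-(prop-1-en-2-yl)cyclobutyl]methyl}-5,7-dihydroxy-2,3-dimethyl-4-oxochroman-8-yl]-3-phenylpropanoate F1. Asymmetric phase-transfer alkylation of F1 with prenyl bromide (N-(9-anthracenylmethyl)cinchonidinium or -cinchoninium bromide, whichever pseudoenantiomer delivers the 6R centre; Cs2CO3, toluene, −20 °C) would then let a chiral ammonium ion pair, not a metal–allyl complex, choose the face and give the methyl ester of 21 F2. The C6 epimers are diastereomers and could be separated at this stage. Saponification (LiOH, THF/H2O, 0 °C) returns to 21.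

Step 12. The phenoxide may be acylated only on oxygen, with the aryl cinnamate failing to pass on to the carbon-bound adduct, or facial control may be poor with this weakly acidic arene nucleophile. The fallback sets out from 16 and returns at 21, reversing the order of the last two operations. Palladium-catalysed prenylation of 16 with 19 (catalyst of step 13, Et3N, THF, 0 °C, kinetic control to disfavour attack at C8) would give the dearomatised vinylogous acid (2R,3R,6R)-6-{[(1R,3S)-2,2-dimethyl-3-(prop-1-en-2-yl)cyclobutyl]methyl}-5-hydroxy-2,3-dimethyl-6-(3-methylbut-2-en-1-yl)-2,3-dihydro-4H-chromene-4,7(6H)-dione F3. This cyclic 1,3-dicarbonyl-type enol is a stronger carbon nucleophile and should undergo the same Michael addition–lactonisation with 17 to the enol lactone of 21 F4. Mild hydrolysis of F4 (LiOH, THF/H2O, 0 °C) gives 21.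

Step 6. β-Elimination of the activated hydroxy ester to ethyl tiglate and double etherification of the triol may outrun the SN2 displacement. The fallback sets out from 8 and returns at 10, making the C–O bond by conjugate addition instead of substitution. Friedel–Crafts acylation of 8 with tigloyl chloride (AlCl3, PhNO2, rt) would give (E)-2-methyl-1-(2,4,6-trihydroxyphenyl)but-2-en-1-one F5. Quinine-catalysed enantioselective intramolecular oxa-Michael addition of F5 (PhCl, rt), followed by acid equilibration of C3 (p-TsOH, toluene), leads to 10.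

**Further compounds**

F1 | step 13 | methyl (3S)-3-[(2R,3R)-6-{[(1R,3S)-2,2-dimethyl-3-(prop-1-en-2-yl)cyclobutyl]methyl}-5,7-dihydroxy-2,3-dimethyl-4-oxochroman-8-yl]-3-phenylpropanoate | C=C(C)[C@@H]1C[C@H](Cc2c(O)c([C@@H](CC(=O)OC)c3ccccc3)c3O[C@H](C)[C@@H](C)C(=O)c3c2O)C1(C)C
F2 | step 13 | methyl ester of 21 | C=C(C)[C@@H]1C[C@H](C[C@@]2(CC=C(C)C)C(=O)C([C@@H](CC(=O)OC)c3ccccc3)=C3O[C@H](C)[C@@H](C)C(=O)C3=C2O)C1(C)C
F3 | step 12 | (2R,3R,6R)-6-{[(1R,3S)-2,2-dimethyl-3-(prop-1-en-2-yl)cyclobutyl]methyl}-5-hydroxy-2,3-dimethyl-6-(3-methylbut-2-en-1-yl)-2,3-dihydro-4H-chromene-4,7(6H)-dione | C=C(C)[C@@H]1C[C@H](C[C@@]2(CC=C(C)C)C(=O)C=C3O[C@H](C)[C@@H](C)C(=O)C3=C2O)C1(C)C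
F4 | step 12 | enol lactone of 21 (O7 acylated by the side-chain carboxyl; 5-oxo dienone form, configuration as in 21) | C=C(C)[C@@H]1C[C@H](C[C@@]2(CC=C(C)C)C(OC(=O)C[C@H]4c5ccccc5)=C4C=3O[C@H](C)[C@@H](C)C(=O)C3C2=O)C1(C)C
F5 | step 6 | (E)-2-methyl-1-(2,4,6-trihydroxyphenyl)but-2-en-1-one | C/C=C(\C)C(=O)c1c(O)cc(O)cc1O
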